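**Plan**

1. Retrosynthetic cuts: first the C8–C(spiro) bond that closes the furan ring, then the O1–C(spiro) N,O-acetal bond between an 8-bromo-1-naphthol and a 3-hydroxyisoindolinone; the lactam ring is cut back to a 3-methoxybenzamide plus DMF (ortho-lithiation), and naphthalene ring A to a 4-aryl-3-methylbutenoic acid (benzannulation).
2. Forward order: ring A of the naphthalene is closed onto the benzyloxyphenyl ring, C8 is brominated and O7 silylated; the lactam ring is made in two steps; the halves are joined through O1; the five-membered furan ring is closed last by C–C bond formation; desilylation ends the route.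
3. Enabling feature: the isoindolinone C3–H lies between the lactam N, the benzo ring and O1, so base gives a planar 10π isoindololate. O1 on naphthalene C1 holds this carbon 1,5 to the peri carbon C8, so palladium inserted at C8–Br gives a six-membered oxapalladacycle that reductively eliminates to the five-membered ring of the naphtho[1,8-bc]furan.
4. Stereochemistry: the only stereocentre (spiro carbon, R in the target) is created in that ring closure under control of a chiral NHC ligand on palladium, enantioconvergently from the racemic N,O-acetal. No later step exposes it to acid, a free N–H or a phenoxide.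

Key step: step 11

**Remarks**

- Naphthalene locants (O1, C2, C3-methyl, C4, O7, C8) are those of the naphthalen-1-ol precursors. Ring A carries O1 and the methyl group, ring B carries O7 and C8. C3 of the isoindolinone becomes the spiro carbon.
- The spiro carbon is R in 19 and, with the same spatial arrangement, S in 18, because the O–Si group raises the CIP rank of the naphthyl branch.
- L*·HI = 1,3-bis[(S)-2,2-dimethyl-1-(2-methylphenyl)propyl]imidazolium iodide or its mirror image. The sense of induction cannot be predicted, so the antipode that gives 18 is fixed on the first run.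
- Compound 1 is taken as a catalogue chemical; it is otherwise one benzylation from 4-hydroxyphenylacetone.

**Route**

Step 1
Reactants: 1 1-[4-(benzyloxy)phenyl]propan-2-one; 2 triethyl phosphonoacetate
Product: 3 ethyl 4-[4-(benzyloxy)phenyl]-3-methylbut-2-enoate (E/Z mixture)
Conditions: NaH, THF, 0 °C to 60 °C
Reagents that add atoms: none
Why: Horner–Wadsworth–Emmons olefination of the methyl ketone should give the trisubstituted enoate, whose E/Z and double-bond-position isomers need no separation because all converge in step 3.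

Step 2
Reactants: 3 ethyl 4-[4-(benzyloxy)phenyl]-3-methylbut-2-enoate
Product: 4 4-[4-(benzyloxy)phenyl]-3-methylbut-2-enoic acid (E/Z mixture)
Conditions: LiOH, THF/MeOH/H2O, rt; then 1 M HCl
Reagents that add atoms: lithium hydroxide, [Li+].[OH-]
Why: Standard saponification of the ethyl ester should leave the benzyl ether untouched.

Step 3
Reactants: 4 4-[4-(benzyloxy)phenyl]-3-methylbut-2-enoic acid
Product: 6 7-(benzyloxy)-3-methylnaphthalen-1-yl acetate, via free naphthol 5 (not isolated)
Conditions: Ac2O, NaOAc, 140 °C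
Reagents that add atoms: acetic anhydride, CC(=O)OC(C)=O
Why: Benzannulation of the Stobbe-cyclisation type (acylative ring closure by ketene 6π-electrocyclisation onto the aryl carbon ortho to the side chain, both ortho positions being equivalent so that only the 7-benzyloxy isomer can form), with the liberated naphthol 5 acetylated in situ.

Step 4
Reactants: 6 7-(benzyloxy)-3-methylnaphthalen-1-yl acetate
Product: 7 7-hydroxy-3-methylnaphthalen-1-yl acetate
Conditions: H2 (1 atm), Pd/C, EtOAc, rt
Reagents that add atoms: none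
Why: Hydrogenolysis of the aryl benzyl ether frees O7 while the aryl acetate keeps O1 masked, which differentiates the two oxygens.

Step 5
Reactants: 7 7-hydroxy-3-methylnaphthalen-1-yl acetate
Product: 8 8-bromo-7-hydroxy-3-methylnaphthalen-1-yl acetate
Conditions: NBS (1.0 equiv), MeCN, −20 °C to 0 °C, dark
Reagents that add atoms: N-bromosuccinimide, O=C1CCC(=O)N1Br
Why: Electrophilic bromination of a 2-naphthol occurs at its α-position, here C8, and the acetate deactivates ring A against attack at C2 or C4.

Step 6
Reactants: 8 8-bromo-7-hydroxy-3-methylnaphthalen-1-yl acetate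
Product: 9 8-bromo-3-methyl-7-[(triisopropylsilyl)oxy]naphthalen-1-yl acetate
Conditions: TIPSOTf, 2,6-lutidine, CH2Cl2, 0 °C
Reagents that add atoms: triisopropylsilyl trifluoromethanesulfonate, CC(C)[Si](OS(=O)(=O)C(F)(F)F)(C(C)C)C(C)C
Why: Silylation of the hindered ortho-bromophenol with the silyl triflate installs a base-stable, fluoride-labile group on O7.

Step 7
Reactants: 9 8-bromo-3-methyl-7-[(triisopropylsilyl)oxy]naphthalen-1-yl acetate
Product: 10 8-bromo-3-methyl-7-[(triisopropylsilyl)oxy]naphthalen-1-ol
Conditions: N2H4·H2O, THF/MeOH, 0 °C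
Reagents that add atoms: none
Why: Hydrazinolysis cleaves the aryl acetate under near-neutral conditions that should leave the aryl silyl ether and the bromide intact.

Step 8
Reactants: 11 3-methoxybenzoyl chloride; 12 2-[(tert-butyldiphenylsilyl)oxy]ethan-1-amine
Product: 13 N-{2-[(tert-butyldiphenylsilyl)oxy]ethyl}-3-methoxybenzamide
Conditions: Et3N, CH2Cl2, 0 °C to rt
Reagents that add atoms: none
Why: Schotten–Baumann-type acylation of the primary amine gives the secondary benzamide that serves as directing group in step 9.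

Step 9
Reactants: 13 N-{2-[(tert-butyldiphenylsilyl)oxy]ethyl}-3-methoxybenzamide
Product: 15 rac-2-{2-[(tert-butyldiphenylsilyl)oxy]ethyl}-3-hydroxy-4-methoxyisoindolin-1-one, via ortho-formyl amide 14 (not isolated)
Conditions: s-BuLi (2.2 equiv), TMEDA, THF, −78 °C; DMF, −78 °C to rt; aq. NH4Cl
Reagents that add atoms: N,N-dimethylformamide, CN(C)C=O
Why: Directed ortho-metalation, in which the lithium amidate and the methoxy group cooperatively direct the second equivalent of s-BuLi to C2 between them, DMF formylates that carbon, and the ortho-formyl amide 14 closes to the racemic hydroxylactam on work-up.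

Step 10
Reactants: 15 rac-2-{2-[(tert-butyldiphenylsilyl)oxy]ethyl}-3-hydroxy-4-methoxyisoindolin-1-one; 10 8-bromo-3-methyl-7-[(triisopropylsilyl)oxy]naphthalen-1-ol
Product: 17 rac-3-({8-bromo-3-methyl-7-[(triisopropylsilyl)oxy]naphthalen-1-yl}oxy)-2-{2-[(tert-butyldiphenylsilyl)oxy]ethyl}-4-methoxyisoindolin-1-one, via chlorolactam 16 (not isolated)
Conditions: SOCl2, CH2Cl2, 0 °C to rt, evaporate; then 10, NaH, THF, 0 °C to rt
Reagents that add atoms: thionyl chloride, O=S(Cl)Cl (chlorine of intermediate 16 only)
Why: The hydroxylactam is converted into the α-chloro lactam (an N-acyliminium chloride equivalent), which should alkylate the naphthoxide on oxygen in the manner of an α-halo ether to give the racemic N,O-acetal, whose stereocentre is erased in step 11.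

Step 11
Reactants: 17 rac-3-({8-bromo-3-methyl-7-[(triisopropylsilyl)oxy]naphthalen-1-yl}oxy)-2-{2-[(tert-butyldiphenylsilyl)oxy]ethyl}-4-methoxyisoindolin-1-one
Product: 18 (S)-2-{2-[(tert-butyldiphenylsilyl)oxy]ethyl}-7-methoxy-7'-methyl-3'-[(triisopropylsilyl)oxy]spiro[isoindoline-1,2'-naphtho[1,8-bc]furan]-3-one
Conditions: Pd(dba)2 (5 mol %), L*·HI (5 mol %), NaOtBu (1.5 equiv), DME, 50 °C, argon
Reagents that add atoms: none
Why: Proposed new method: NaOtBu should remove the C3–H of racemic 17 to give a planar, aromatic 10π isoindol-1-olate (the C3 configuration is erased, so the step is enantioconvergent), zerovalent palladium inserts into the C8–Br bond, the carbanion is transferred to divalent palladium to give a six-membered oxapalladacycle (Pd, C8, C8a, C1, O1, C3), and C(sp2)–C(sp3) reductive elimination forms the C8–C3 bond. The closest known reaction type is the asymmetric palladium–NHC intramolecular α-arylation of α-alkoxy anilides to 3-alkoxy-3-aryl oxindoles; here the carbanion is a lactam-stabilised benzylic N,O-acetal carbon instead of an amide enolate carbon. The one ring closed is the five-membered furan ring of the naphtho[1,8-bc]furan, closed by reductive elimination from the six-membered palladacycle (formally 5-exo with respect to the aryl–palladium bond). The new spiro stereocentre is controlled by the chiral NHC ligand, which should differentiate the two faces of the isoindololate in the C–C bond-forming event. The step needs C-arylation at C8 without hydrodebromination: the peri relation of O1 and C8 allows no other ring size, the carbonyl oxygen of the anion cannot reach palladium in a reasonable ring, the palladium-bound C3 has no β-hydrogen, the O7 silyl ether blocks phenoxide coordination, and the silylated side chain removes the alkoxide that could otherwise reduce the aryl–palladium intermediate.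

Step 12
Reactants: 18 (S)-2-{2-[(tert-butyldiphenylsilyl)oxy]ethyl}-7-methoxy-7'-methyl-3'-[(triisopropylsilyl)oxy]spiro[isoindoline-1,2'-naphtho[1,8-bc]furan]-3-one
Product: 19 (R)-3'-hydroxy-2-(2-hydroxyethyl)-7-methoxy-7'-methylspiro[isoindoline-1,2'-naphtho[1,8-bc]furan]-3-one (CNP0434366.1)
Conditions: TBAF, AcOH (1:1), THF, 0 °C to rt
Reagents that add atoms: none
Why: Acetic-acid-buffered fluoride should remove both silyl groups without generating a free phenoxide or a strong acid, so the N-acyl N,O-ketal stereocentre is expected to be kept.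

**Compound list**

1 | 1-[4-(benzyloxy)phenyl]propan-2-one | CC(=O)Cc1ccc(OCc2ccccc2)cc1 | starting material
2 | triethyl phosphonoacetate | CCOC(=O)CP(=O)(OCC)OCC | starting material
3 | ethyl 4-[4-(benzyloxy)phenyl]-3-methylbut-2-enoate (E/Z mixture, E drawn) | CCOC(=O)/C=C(\C)Cc1ccc(OCc2ccccc2)cc1 | intermediate
4 | 4-[4-(benzyloxy)phenyl]-3-methylbut-2-enoic acid (E/Z mixture, E drawn) | OC(=O)/C=C(\C)Cc1ccc(OCc2ccccc2)cc1 | intermediate
5 | 7-(benzyloxy)-3-methylnaphthalen-1-ol | Cc1cc(O)c2cc(OCc3ccccc3)ccc2c1 | intermediate (not isolated)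
6 | 7-(benzyloxy)-3-methylnaphthalen-1-yl acetate | CC(=O)Oc1cc(C)cc2ccc(OCc3ccccc3)cc12 | intermediate
7 | 7-hydroxy-3-methylnaphthalen-1-yl acetate | CC(=O)Oc1cc(C)cc2ccc(O)cc12 | intermediate
8 | 8-bromo-7-hydroxy-3-methylnaphthalen-1-yl acetate | CC(=O)Oc1cc(C)cc2ccc(O)c(Br)c12 | intermediate
9 | 8-bromo-3-methyl-7-[(triisopropylsilyl)oxy]naphthalen-1-yl acetate | CC(=O)Oc1cc(C)cc2ccc(O[Si](C(C)C)(C(C)C)C(C)C)c(Br)c12 | intermediate
10 | 8-bromo-3-methyl-7-[(triisopropylsilyl)oxy]naphthalen-1-ol | Oc1cc(C)cc2ccc(O[Si](C(C)C)(C(C)C)C(C)C)c(Br)c12 | intermediate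
11 | 3-methoxybenzoyl chloride | COc1cccc(C(Cl)=O)c1 | starting material
12 | 2-[(tert-butyldiphenylsilyl)oxy]ethan-1-amine | NCCO[Si](c1ccccc1)(c1ccccc1)C(C)(C)C | starting material
13 | N-{2-[(tert-butyldiphenylsilyl)oxy]ethyl}-3-methoxybenzamide | COc1cccc(C(=O)NCCO[Si](c2ccccc2)(c2ccccc2)C(C)(C)C)c1 | intermediate
14 | N-{2-[(tert-butyldiphenylsilyl)oxy]ethyl}-2-formyl-3-methoxybenzamide | COc1cccc(C(=O)NCCO[Si](c2ccccc2)(c2ccccc2)C(C)(C)C)c1C=O | intermediate (not isolated)
15 | rac-2-{2-[(tert-butyldiphenylsilyl)oxy]ethyl}-3-hydroxy-4-methoxyisoindolin-1-one | COc1cccc2C(=O)N(CCO[Si](c3ccccc3)(c3ccccc3)C(C)(C)C)C(O)c12 | intermediate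
16 | rac-2-{2-[(tert-butyldiphenylsilyl)oxy]ethyl}-3-chloro-4-methoxyisoindolin-1-one | COc1cccc2C(=O)N(CCO[Si](c3ccccc3)(c3ccccc3)C(C)(C)C)C(Cl)c12 | intermediate (not isolated)
17 | rac-3-({8-bromo-3-methyl-7-[(triisopropylsilyl)oxy]naphthalen-1-yl}oxy)-2-{2-[(tert-butyldiphenylsilyl)oxy]ethyl}-4-methoxyisoindolin-1-one | COc1cccc2C(=O)N(CCO[Si](c3ccccc3)(c3ccccc3)C(C)(C)C)C(Oc3cc(C)cc4ccc(O[Si](C(C)C)(C(C)C)C(C)C)c(Br)c34)c12 | intermediate
18 | (S)-2-{2-[(tert-butyldiphenylsilyl)oxy]ethyl}-7-methoxy-7'-methyl-3'-[(triisopropylsilyl)oxy]spiro[isoindoline-1,2'-naphtho[1,8-bc]furan]-3-one | COc1cccc2c1[C@@]1(Oc3cc(C)cc4ccc(O[Si](C(C)C)(C(C)C)C(C)C)c1c34)N(CCO[Si](c5ccccc5)(c5ccccc5)C(C)(C)C)C2=O | intermediate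
19 | (R)-3'-hydroxy-2-(2-hydroxyethyl)-7-methoxy-7'-methylspiro[isoindoline-1,2'-naphtho[1,8-bc]furan]-3-one | COc1cccc2c1[C@@]1(Oc3cc(C)cc4ccc(O)c1c34)N(CCO)C2=O | target

**Step count and risks**

Total step count: 12. Longest linear sequence: 10 steps (steps 1 to 7, then 10, 11 and 12).

Step 11 (bears the label). Oxidative addition at the doubly flanked C8–Br bond may be slow, so that hydrodebromination or decay of the electron-rich isoindololate outruns ring closure; the ligand may also discriminate the two faces poorly. The fallback makes the C8–C(spiro) bond by known acid chemistry and closes the ring through oxygen; it sets out from hydroxylactam 15 and naphthol acetate 7 and comes back at target 19. TsOH-catalysed amidoalkylation (aza-Friedel–Crafts reaction of the N-acyliminium ion from 15) at C8 of 7, the α-position of the 2-naphthol unit, should give the 3-(8-acetoxy-2-hydroxy-6-methylnaphthalen-1-yl)isoindolinone F1. Hydrazinolysis should give the naphthalenediol F2. DDQ oxidation to the ortho-quinone methide and its capture by the peri hydroxyl O1 should give the racemic spiro N,O-ketal F3. Preparative chiral SFC should give the (R)-enantiomer F4, while the other enantiomer in F3 is racemised with TsOH and recycled. TBAF/AcOH then gives 19.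

Step 10. O-alkylation of the naphthoxide, which is crowded by the peri bromine, may lose to C-alkylation at C2 or C4 or to hydrolysis of the chlorolactam. The fallback joins the halves before the bromine is introduced; it sets out from 7 and comes back at 17. TIPSOTf and 2,6-lutidine should give the bromine-free silyl ether acetate F5, and hydrazinolysis the unhindered naphthol F6. O-alkylation of its sodium salt with chlorolactam 16 (made from 15 as in step 10) should give the N,O-acetal F7. Cs2CO3 in wet DMF cleaves only the aryl silyl ether, giving the phenol F8. NBS with catalytic i-Pr2NH, which brominates ortho to a free phenol, should give the C8 bromide F9. TIPSOTf with 2,6-lutidine returns to 17.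

Step 5. Bromination may go to C6 or occur twice, or NBS may oxidise the free electron-rich naphthol, because the peri acetate shields C8. The fallback brominates at the ether stage and then removes the benzyl group with a Lewis acid instead of hydrogen; it sets out from 6 and comes back at 8. NBS in MeCN should brominate the α-position of the 2-alkoxynaphthalene unit to give the bromo benzyl ether F10. BCl3 with pentamethylbenzene in CH2Cl2 at −78 °C then removes the benzyl group without touching the bromide or the acetate, giving 8.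

**Further compounds**

F1 | step 11 | rac-3-(8-acetoxy-2-hydroxy-6-methylnaphthalen-1-yl)-2-{2-[(tert-butyldiphenylsilyl)oxy]ethyl}-4-methoxyisoindolin-1-one | COc1cccc2C(=O)N(CCO[Si](c3ccccc3)(c3ccccc3)C(C)(C)C)C(c3c(O)ccc4cc(C)cc(OC(C)=O)c34)c12
F2 | step 11 | rac-2-{2-[(tert-butyldiphenylsilyl)oxy]ethyl}-3-(2,8-dihydroxy-6-methylnaphthalen-1-yl)-4-methoxyisoindolin-1-one | COc1cccc2C(=O)N(CCO[Si](c3ccccc3)(c3ccccc3)C(C)(C)C)C(c3c(O)ccc4cc(C)cc(O)c34)c12
F3 | step 11 | rac-2-{2-[(tert-butyldiphenylsilyl)oxy]ethyl}-3'-hydroxy-7-methoxy-7'-methylspiro[isoindoline-1,2'-naphtho[1,8-bc]furan]-3-one | COc1cccc2c1C1(Oc3cc(C)cc4ccc(O)c1c34)N(CCO[Si](c5ccccc5)(c5ccccc5)C(C)(C)C)C2=O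
F4 | step 11 | (R)-2-{2-[(tert-butyldiphenylsilyl)oxy]ethyl}-3'-hydroxy-7-methoxy-7'-methylspiro[isoindoline-1,2'-naphtho[1,8-bc]furan]-3-one | COc1cccc2c1[C@@]1(Oc3cc(C)cc4ccc(O)c1c34)N(CCO[Si](c5ccccc5)(c5ccccc5)C(C)(C)C)C2=O
F5 | step 10 | 3-methyl-7-[(triisopropylsilyl)oxy]naphthalen-1-yl acetate | CC(=O)Oc1cc(C)cc2ccc(O[Si](C(C)C)(C(C)C)C(C)C)cc12
F6 | step 10 | 3-methyl-7-[(triisopropylsilyl)oxy]naphthalen-1-ol | Oc1cc(C)cc2ccc(O[Si](C(C)C)(C(C)C)C(C)C)cc12
F7 | step 10 | rac-2-{2-[(tert-butyldiphenylsilyl)oxy]ethyl}-4-methoxy-3-({3-methyl-7-[(triisopropylsilyl)oxy]naphthalen-1-yl}oxy)isoindolin-1-one | COc1cccc2C(=O)N(CCO[Si](c3ccccc3)(c3ccccc3)C(C)(C)C)C(Oc3cc(C)cc4ccc(O[Si](C(C)C)(C(C)C)C(C)C)cc34)c12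
F8 | step 10 | rac-2-{2-[(tert-butyldiphenylsilyl)oxy]ethyl}-3-[(7-hydroxy-3-methylnaphthalen-1-yl)oxy]-4-methoxyisoindolin-1-one | COc1cccc2C(=O)N(CCO[Si](c3ccccc3)(c3ccccc3)C(C)(C)C)C(Oc3cc(C)cc4ccc(O)cc34)c12
F9 | step 10 | rac-3-[(8-bromo-7-hydroxy-3-methylnaphthalen-1-yl)oxy]-2-{2-[(tert-butyldiphenylsilyl)oxy]ethyl}-4-methoxyisoindolin-1-one | COc1cccc2C(=O)N(CCO[Si](c3ccccc3)(c3ccccc3)C(C)(C)C)C(Oc3cc(C)cc4ccc(O)c(Br)c34)c12
F10 | step 5 | 7-(benzyloxy)-8-bromo-3-methylnaphthalen-1-yl acetate | CC(=O)Oc1cc(C)cc2ccc(OCc3ccccc3)c(Br)c12
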